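**Plan**

- Retrosynthesis: first the two aryl O–Si bonds; then the C2–C3 bond of the pyranone ring, which in the precursor is a C2–O–C3 bridge, so the chromanone is the ring-contraction product of a seven-membered 4H-1,3-benzodioxepin-5-one; then the two acetal C–O bonds at C2 (α-hydroxy ketone + aldehyde); last the C–O bond alpha to the ketone and the two aryl–prenyl bonds.
- Forward: rings A and B are bought as bromophenols, silylated and prenylated by Stille coupling; the A-ring methyl ketone is hydroxylated; acetalisation joins the halves in a seven-membered ring; this ring contracts to the six-membered C ring; desilylation ends the route.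
- Enabling feature: C2 is at once the acetal carbon between O1 and the oxygen on C3 and a para-oxybenzylic carbon (easy ionisation), and C3 lies alpha to the C4 aryl ketone (enolisable), so a shift of C2 from oxygen to carbon turns the acetal into the α-ketol.
- Stereochemistry: the acetal is racemic; ionisation erases its stereocentre and a chiral Lewis acid sets C2 (R) on recombination (stereoconvergent), while C3 (R) follows as the thermodynamically preferred trans epimer.

Key step: step 7

Assumption: the sense of induction of the chiral Lewis acid in step 7 cannot be derived from precedent, so the ligand antipode that leads to (2R,3R) is meant; compounds 1 and 6, tributyl(3-methylbut-2-en-1-yl)stannane and the Davis oxaziridine are taken as commercially available.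

**Route**

Step 1
Reactants: 1 1-(5-bromo-2,4-dihydroxyphenyl)ethan-1-one
Product: 2 1-{5-bromo-2-hydroxy-4-[(triisopropylsilyl)oxy]phenyl}ethan-1-one
Conditions: TIPSCl (1.1 equiv), imidazole (2.2 equiv), DMF, 0 °C to rt
Reagents that add atoms: chlorotriisopropylsilane, CC(C)[Si](Cl)(C(C)C)C(C)C
Why: Imidazole-promoted silyl ether formation; the 2-OH is held in a hydrogen bond to the acetyl carbonyl, so the 4-OH should be silylated alone.

Step 2
Reactants: 2 1-{5-bromo-2-hydroxy-4-[(triisopropylsilyl)oxy]phenyl}ethan-1-one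
Product: 3 1-{2-hydroxy-5-(3-methylbut-2-en-1-yl)-4-[(triisopropylsilyl)oxy]phenyl}ethan-1-one
Conditions: prenyl-SnBu3 (1.3 equiv), Pd(PPh3)4 (5 mol %), DMF (degassed), 95 °C
Reagents that add atoms: tributyl(3-methylbut-2-en-1-yl)stannane, CCCC[Sn](CCCC)(CCCC)CC=C(C)C
Why: Migita–Kosugi–Stille coupling; after oxidative addition into the aryl C–Br bond the prenyl group is transferred through its unsubstituted alpha carbon to give the linear 3-methylbut-2-enyl arene, and the chelated phenol, ketone and silyl ether are inert under these neutral conditions.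

Step 3
Reactants: 3 1-{2-hydroxy-5-(3-methylbut-2-en-1-yl)-4-[(triisopropylsilyl)oxy]phenyl}ethan-1-one
Product: 5 2-hydroxy-1-{2-hydroxy-5-(3-methylbut-2-en-1-yl)-4-[(triisopropylsilyl)oxy]phenyl}ethan-1-one, via dipotassium dianion 4 (not isolated)
Conditions: KHMDS (2.3 equiv), THF, −78 °C; then Davis oxaziridine (1.2 equiv), −78 °C; AcOH quench
Reagents that add atoms: 3-phenyl-2-(phenylsulfonyl)oxaziridine (Davis oxaziridine), O=S(=O)(N1OC1c1ccccc1)c1ccccc1
Why: Davis enolate hydroxylation; the kinetic methyl-ketone enolate of the phenoxide attacks the electrophilic oxygen of the N-sulfonyloxaziridine, a reagent that, unlike a peracid, should not epoxidise the trisubstituted prenyl alkene.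

Step 4
Reactants: 6 3-bromo-4-hydroxybenzaldehyde
Product: 7 3-bromo-4-[(triisopropylsilyl)oxy]benzaldehyde
Conditions: TIPSCl (1.1 equiv), imidazole (2.2 equiv), DMF, rt
Reagents that add atoms: chlorotriisopropylsilane, CC(C)[Si](Cl)(C(C)C)C(C)C
Why: Imidazole-promoted silylation of the only hydroxyl group; the aldehyde is not affected.

Step 5
Reactants: 7 3-bromo-4-[(triisopropylsilyl)oxy]benzaldehyde
Product: 8 3-(3-methylbut-2-en-1-yl)-4-[(triisopropylsilyl)oxy]benzaldehyde
Conditions: prenyl-SnBu3 (1.3 equiv), Pd(PPh3)4 (5 mol %), DMF (degassed), 95 °C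
Reagents that add atoms: tributyl(3-methylbut-2-en-1-yl)stannane, CCCC[Sn](CCCC)(CCCC)CC=C(C)C
Why: Migita–Kosugi–Stille coupling as in step 2; the aldehyde tolerates the neutral conditions and the prenyl group should again be delivered in its linear form.

Step 6
Reactants: 8 3-(3-methylbut-2-en-1-yl)-4-[(triisopropylsilyl)oxy]benzaldehyde; 5 2-hydroxy-1-{2-hydroxy-5-(3-methylbut-2-en-1-yl)-4-[(triisopropylsilyl)oxy]phenyl}ethan-1-one
Product: 10 rac-7-(3-methylbut-2-en-1-yl)-2-{3-(3-methylbut-2-en-1-yl)-4-[(triisopropylsilyl)oxy]phenyl}-8-[(triisopropylsilyl)oxy]-2H-1,3-benzodioxepin-5(4H)-one, via dimethyl acetal 9 (not isolated)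
Conditions: (i) HC(OMe)3, PPTS (cat.), MeOH, rt, then evaporation; (ii) 5, PPTS (5 mol %), 5 Å MS, benzene, 50 °C, high dilution
Reagents that add atoms: none
Why: Acid-catalysed transacetalisation; the dimethyl acetal ionises under PPTS and is captured first by the primary alcohol and then by the phenol in a seven-membered ring closure driven by removal of methanol, and the new acetal stereocentre may form as a racemate because step 7 erases it.

Step 7
Reactants: 10 rac-7-(3-methylbut-2-en-1-yl)-2-{3-(3-methylbut-2-en-1-yl)-4-[(triisopropylsilyl)oxy]phenyl}-8-[(triisopropylsilyl)oxy]-2H-1,3-benzodioxepin-5(4H)-one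
Product: 11 (2R,3R)-3-hydroxy-6-(3-methylbut-2-en-1-yl)-2-{3-(3-methylbut-2-en-1-yl)-4-[(triisopropylsilyl)oxy]phenyl}-7-[(triisopropylsilyl)oxy]-2,3-dihydro-4H-chromen-4-one
Conditions: Ni(OTf)2 (10 mol %), chiral N,N′-dioxide ligand (pipecolic acid-derived bis-anilide, 11 mol %), i-Pr2NEt (20 mol %), 4 Å MS, CH2Cl2, 0 °C to rt, Ar
Reagents that add atoms: none
Why: Proposed new method: the chiral Ni(II) Lewis acid binds racemic 10 as a five-membered chelate through the C5 ketone oxygen and the neighbouring ring oxygen O3, which selects the C2–O3 acetal bond for heterolysis and gives a para-silyloxybenzyl-stabilised aryloxycarbenium ion (C2 planar, the acetal stereocentre erased) that stays tethered through O1 to the nickel alkoxide of the α-hydroxy ketone; the amine turns this chelate into the (Z)-enediolate, whose CH carbon (C4 of 10, C3 of 11) recombines with C2, so that C2 has moved from oxygen to carbon (formal [1,2] O-to-C shift) and the seven-membered ring has contracted to the chromanone. The closest known reaction types are Petasis–Ferrier and catalytic asymmetric [1,3] O-to-C rearrangements of racemic enol acetals (ionisation and recombination inside a chiral Lewis acid complex), the [1,2]-Wittig shift of acetal carbons, and direct aldol additions of chelated metal enediolates of 2-hydroxyacetophenones. The six-membered ring closes by C–C bond formation in a 6-(enolendo)-endo-trig mode. C2 (R) is controlled by the ligand, which should leave only one face of the chelated enediolate open to the tethered carbenium carbon, so both enantiomers of 10 converge; C3 is formed in the same closure and, being alpha to the ketone, is brought to the more stable trans arrangement (3R, both substituents equatorial) by enolisation under the reaction conditions without touching C2. The step needs cleavage of C2–O3 and not C2–O1, and C- and not O-recombination: the chelate is meant to secure the first (ionisation on the O1 side only reopens and recloses the acetal), and the irreversible gain of a C–C bond and a conjugated aryl ketone secures the second.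

Step 8
Reactants: 11 (2R,3R)-3-hydroxy-6-(3-methylbut-2-en-1-yl)-2-{3-(3-methylbut-2-en-1-yl)-4-[(triisopropylsilyl)oxy]phenyl}-7-[(triisopropylsilyl)oxy]-2,3-dihydro-4H-chromen-4-one
Product: 12 Lespeflorin B1, (2R,3R)-3,7-dihydroxy-2-[4-hydroxy-3-(3-methylbut-2-en-1-yl)phenyl]-6-(3-methylbut-2-en-1-yl)-2,3-dihydro-4H-chromen-4-one
Conditions: TBAF (2.2 equiv), AcOH (2.5 equiv), THF, 0 °C
Reagents that add atoms: none
Why: Fluoride-induced cleavage of the two aryl silyl ethers; the acetic acid buffer keeps the phenols protonated, so neither retro-oxa-Michael opening of the C ring nor epimerisation through a 4′-phenoxide (quinone methide) should set in, and the prenyl groups and the α-ketol are not affected.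

**Compound list**

1 | 1-(5-bromo-2,4-dihydroxyphenyl)ethan-1-one | CC(=O)c1cc(Br)c(O)cc1O | starting material
2 | 1-{5-bromo-2-hydroxy-4-[(triisopropylsilyl)oxy]phenyl}ethan-1-one | CC(=O)c1cc(Br)c(O[Si](C(C)C)(C(C)C)C(C)C)cc1O | intermediate
3 | 1-{2-hydroxy-5-(3-methylbut-2-en-1-yl)-4-[(triisopropylsilyl)oxy]phenyl}ethan-1-one | CC(=O)c1cc(CC=C(C)C)c(O[Si](C(C)C)(C(C)C)C(C)C)cc1O | intermediate
4 | dipotassium enolate-phenoxide (dianion) of 3, formed in the flask | C=C([O-])c1cc(CC=C(C)C)c(O[Si](C(C)C)(C(C)C)C(C)C)cc1[O-].[K+].[K+] | intermediate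
5 | 2-hydroxy-1-{2-hydroxy-5-(3-methylbut-2-en-1-yl)-4-[(triisopropylsilyl)oxy]phenyl}ethan-1-one | OCC(=O)c1cc(CC=C(C)C)c(O[Si](C(C)C)(C(C)C)C(C)C)cc1O | intermediate
6 | 3-bromo-4-hydroxybenzaldehyde | O=Cc1ccc(O)c(Br)c1 | starting material
7 | 3-bromo-4-[(triisopropylsilyl)oxy]benzaldehyde | O=Cc1ccc(O[Si](C(C)C)(C(C)C)C(C)C)c(Br)c1 | intermediate
8 | 3-(3-methylbut-2-en-1-yl)-4-[(triisopropylsilyl)oxy]benzaldehyde | O=Cc1ccc(O[Si](C(C)C)(C(C)C)C(C)C)c(CC=C(C)C)c1 | intermediate
9 | dimethyl acetal of 8, formed in the flask | COC(OC)c1ccc(O[Si](C(C)C)(C(C)C)C(C)C)c(CC=C(C)C)c1 | intermediate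
10 | rac-7-(3-methylbut-2-en-1-yl)-2-{3-(3-methylbut-2-en-1-yl)-4-[(triisopropylsilyl)oxy]phenyl}-8-[(triisopropylsilyl)oxy]-2H-1,3-benzodioxepin-5(4H)-one (racemic at the acetal carbon) | O=C1COC(c2ccc(O[Si](C(C)C)(C(C)C)C(C)C)c(CC=C(C)C)c2)Oc2cc(O[Si](C(C)C)(C(C)C)C(C)C)c(CC=C(C)C)cc21 | intermediate
11 | (2R,3R)-3-hydroxy-6-(3-methylbut-2-en-1-yl)-2-{3-(3-methylbut-2-en-1-yl)-4-[(triisopropylsilyl)oxy]phenyl}-7-[(triisopropylsilyl)oxy]-2,3-dihydro-4H-chromen-4-one | CC(C)=CCc1cc([C@H]2Oc3cc(O[Si](C(C)C)(C(C)C)C(C)C)c(CC=C(C)C)cc3C(=O)[C@@H]2O)ccc1O[Si](C(C)C)(C(C)C)C(C)C | intermediate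
12 | Lespeflorin B1, (2R,3R)-3,7-dihydroxy-2-[4-hydroxy-3-(3-methylbut-2-en-1-yl)phenyl]-6-(3-methylbut-2-en-1-yl)-2,3-dihydro-4H-chromen-4-one | CC(C)=CCc1cc([C@H]2Oc3cc(O)c(CC=C(C)C)cc3C(=O)[C@@H]2O)ccc1O | target

**Count**

Total steps: 8. Longest linear sequence: 6 (steps 1, 2, 3, 6, 7, 8).

**Steps most likely to fail**

1. Step 7 (proposed new method). Heterolysis may take place mainly on the aryl-oxygen side of the acetal, which does not lead on and, with traces of water, ends in loss of the aldehyde. Recombination may occur with poor facial discrimination. The product may open by beta-elimination of the phenoxide and reclose without control. The fallback uses known chemistry, sets out from 3 and 8 and returns at 11. The chelated phenol of 3 is protected (MOMCl, i-Pr2NEt, CH2Cl2) to give the methoxymethyl ether F1. Its lithium enolate (LiHMDS, THF, −78 °C) adds to 8 to give the aldol F2. Mesylation (MsCl, Et3N) gives the mesylate F3, and DBU eliminates to the (E)-chalcone F4. Juliá–Colonna epoxidation (poly-L-leucine, urea–H2O2, DBU, THF) is nucleophilic, leaves the prenyl groups alone and should give the (αR,βS)-epoxy ketone F5. Dilute HCl in MeOH/THF removes the methoxymethyl group, and the freed phenol opens the oxirane at the benzylic carbon with inversion (6-endo) to give the trans-(2R,3R) compound 11.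

2. Step 6. The equilibrium may favour open-chain or oligomeric acetals over the seven-membered ring (loss of the phenol–ketone hydrogen bond, ring strain), and acid may induce aldol-type condensation of the ketol with the aldehyde. The fallback sets out from 5 and 8 and returns at 10, and replaces the equilibrium exchange by a kinetic silyl-transfer acetalisation (Noyori conditions). Compound 5 is converted (N,O-bis(trimethylsilyl)acetamide, CH2Cl2) into its bis(trimethylsilyl) ether F6. F6 reacts with the free aldehyde 8 under catalytic TMSOTf at −78 °C. The irreversible formation of a disiloxane, not the removal of methanol, drives the ring closure, and no Brønsted acid is present.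

3. Step 3. The dianion may form incompletely, the product may be oxidised further through its enediolate, or the product alkoxide may add to the sulfonimine by-product. The fallback sets out from 2 and returns at 5, and introduces the oxygen by Rubottom oxidation before the alkene is present. Compound 2 is silylated (TMSOTf, Et3N) to the bis-silyl compound F7 (trimethylsilyl enol ether and aryl trimethylsilyl ether). m-CPBA gives the α-silyloxy ketone F8. Methanolic citric acid removes both trimethylsilyl groups to give the bromo ketol F9. The Stille coupling of step 2, applied to F9, gives 5.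

**Further compounds**

F1 | step 7 | 1-{2-(methoxymethoxy)-5-(3-methylbut-2-en-1-yl)-4-[(triisopropylsilyl)oxy]phenyl}ethan-1-one | CC(=O)c1cc(CC=C(C)C)c(O[Si](C(C)C)(C(C)C)C(C)C)cc1OCOC
F2 | step 7 | rac-3-hydroxy-1-{2-(methoxymethoxy)-5-(3-methylbut-2-en-1-yl)-4-[(triisopropylsilyl)oxy]phenyl}-3-{3-(3-methylbut-2-en-1-yl)-4-[(triisopropylsilyl)oxy]phenyl}propan-1-one | OC(CC(=O)c1cc(CC=C(C)C)c(O[Si](C(C)C)(C(C)C)C(C)C)cc1OCOC)c1ccc(O[Si](C(C)C)(C(C)C)C(C)C)c(CC=C(C)C)c1
F3 | step 7 | methanesulfonate of F2 | CS(=O)(=O)OC(CC(=O)c1cc(CC=C(C)C)c(O[Si](C(C)C)(C(C)C)C(C)C)cc1OCOC)c1ccc(O[Si](C(C)C)(C(C)C)C(C)C)c(CC=C(C)C)c1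
F4 | step 7 | (E)-1-{2-(methoxymethoxy)-5-(3-methylbut-2-en-1-yl)-4-[(triisopropylsilyl)oxy]phenyl}-3-{3-(3-methylbut-2-en-1-yl)-4-[(triisopropylsilyl)oxy]phenyl}prop-2-en-1-one | O=C(/C=C/c1ccc(O[Si](C(C)C)(C(C)C)C(C)C)c(CC=C(C)C)c1)c1cc(CC=C(C)C)c(O[Si](C(C)C)(C(C)C)C(C)C)cc1OCOC
F5 | step 7 | {2-(methoxymethoxy)-5-(3-methylbut-2-en-1-yl)-4-[(triisopropylsilyl)oxy]phenyl}[(2R,3S)-3-{3-(3-methylbut-2-en-1-yl)-4-[(triisopropylsilyl)oxy]phenyl}oxiran-2-yl]methanone | O=C(c1cc(CC=C(C)C)c(O[Si](C(C)C)(C(C)C)C(C)C)cc1OCOC)[C@@H]1O[C@H]1c1ccc(O[Si](C(C)C)(C(C)C)C(C)C)c(CC=C(C)C)c1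
F6 | step 6 | bis(trimethylsilyl) ether of 5 | C[Si](C)(C)OCC(=O)c1cc(CC=C(C)C)c(O[Si](C(C)C)(C(C)C)C(C)C)cc1O[Si](C)(C)C
F7 | step 3 | trimethylsilyl enol ether and aryl trimethylsilyl ether of 2 | C=C(O[Si](C)(C)C)c1cc(Br)c(O[Si](C(C)C)(C(C)C)C(C)C)cc1O[Si](C)(C)C
F8 | step 3 | 1-{5-bromo-4-[(triisopropylsilyl)oxy]-2-[(trimethylsilyl)oxy]phenyl}-2-[(trimethylsilyl)oxy]ethan-1-one | C[Si](C)(C)OCC(=O)c1cc(Br)c(O[Si](C(C)C)(C(C)C)C(C)C)cc1O[Si](C)(C)C
F9 | step 3 | 1-{5-bromo-2-hydroxy-4-[(triisopropylsilyl)oxy]phenyl}-2-hydroxyethan-1-one | OCC(=O)c1cc(Br)c(O[Si](C(C)C)(C(C)C)C(C)C)cc1O
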